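## Retrosynthetic overview

- **Feature:** the ester carbonyl carbon C1 sits between the benzylic oxygen and C2 of a saturated, unbranched C2–C23 chain of 22 carbons. The only ring is the phenyl ring, and there is no stereocentre.
- **Disconnection:** the C1–C2 and C1–O(benzyl) bonds are cut together. C2–C23 becomes the even-numbered α-olefin 1-docosene (1), C1 becomes carbon monoxide (2), and the OCH2Ph part becomes benzyl alcohol (3).
- **Forward:** one Pd–H catalysed, linear-selective hydrobenzyloxycarbonylation joins the three purchased components directly to the target.
- **Ring formation:** none. The phenyl ring is bought with 3.

Key step: step 1

Remark on stereochemistry: the target has no stereocentre and no stereogenic double bond, so it is achiral and only one form exists to be made.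

Remark on numbering: the two catalyst-bound species that carry the chain are numbered (4, 5) and drawn without the weakly held fourth ligand; free internal docosenes formed reversibly by chain walking are a shifting mixture of positional and E/Z isomers that re-enters the cycle at 4, so they are treated as a resting form of 1.

## Route

Step 1
Reactants: 1 1-docosene; 2 carbon monoxide; 3 benzyl alcohol
Product: 6 benzyl tricosanoate, via docosylpalladium cation 4 (not isolated), via tricosanoylpalladium cation 5 (not isolated)
Conditions: Pd(OAc)2 (1 mol %), 1,2-bis(di-tert-butylphosphinomethyl)benzene (dtbpx, 5 mol %), MeSO3H (10 mol %), CO (30 bar), BnOH (5 equiv), degassed toluene, 90 °C, autoclave; silica plug, then crystallisation from cold MeOH/acetone (excess BnOH stays in the liquor)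
Reagents that add atoms: carbon monoxide (2), [C-]#[O+]; benzyl alcohol (3), OCc1ccccc1
Why: This is a hydride-cycle hydroalkoxycarbonylation (hydroesterification, Reppe-type carbonylation) of an alkene: MeSO3H turns the Pd(0)/dtbpx complex into a cationic Pd–H, which inserts the C=C bond of 1, and fast reversible β-hydride elimination/re-insertion lets the metal travel along the chain until it rests as the primary alkyl 4. Migratory insertion of 2 into the Pd–CH2 bond of 4 makes the C1–C2 bond (acyl 5), and attack of 3 on the acyl carbon of 5 makes the C1–O bond, releases 6 and gives back the hydride, so that all atoms of 1, 2 and 3 end up in 6 and no co-product arises. The closest known chemistry is the isomerising methoxycarbonylation of long-chain terminal and internal olefins and unsaturated fatty esters with the same Pd/dtbpx/sulfonic acid system, which also accepts higher primary alcohols, benzylic ones included. No ring is closed and no stereocentre is formed, so neither a mode of closure nor a stereocontrol element is involved. The selectivity that matters is linear against branched, that is C1 bound to the chain terminus and not to an inner carbon: the four tert-butyl groups of the wide-bite-angle chelate raise the barriers for CO insertion and above all for alcoholysis at any secondary alkyl or acyl, while the substrate, an unbranched hydrocarbon without a second functional group or branch point to hold the walking metal, lets every isomerised olefin drain through 4. The benzyl ester should survive because no H2 is present for hydrogenolysis and the small, phosphine-buffered amount of acid should not ionise the benzylic C–O bond at 90 °C.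

## Compound list

1 | 1-docosene (docos-1-ene, single-cut C22 grade) | CCCCCCCCCCCCCCCCCCCCC=C | starting material
2 | carbon monoxide | [C-]#[O+] | starting material
3 | benzyl alcohol | OCc1ccccc1 | starting material
4 | [(dtbpx)Pd(n-docosyl)]+ mesylate, primary alkyl, fourth site β-agostic or solvent (not drawn) | CCCCCCCCCCCCCCCCCCCCCC[Pd-]1[P+](C(C)(C)C)(C(C)(C)C)Cc2ccccc2C[P+]1(C(C)(C)C)C(C)(C)C.CS(=O)(=O)[O-] | intermediate
5 | [(dtbpx)Pd(tricosanoyl)]+ mesylate, linear acyl, fourth site CO or solvent (not drawn) | CCCCCCCCCCCCCCCCCCCCCCC(=O)[Pd-]1[P+](C(C)(C)C)(C(C)(C)C)Cc2ccccc2C[P+]1(C(C)(C)C)C(C)(C)C.CS(=O)(=O)[O-] | intermediate
6 | benzyl tricosanoate (achiral) | CCCCCCCCCCCCCCCCCCCCCCC(=O)OCc1ccccc1 | target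

## Step count and risks

Total step count: 1
Longest linear sequence: 1 step

Steps most likely to fail (the route has a single step, so the list has one entry):

**Step 1.** Three processes could spoil it, and a fourth point concerns the grade of 1:
- Linear selectivity may erode through carbonylation at a secondary carbon. This would put branched isomers into a waxy product from which they are hard to remove by chromatography or crystallisation.
- Alcoholysis of 5 may be slow, because the alcohol is bulkier than methanol and diluted in a medium of low polarity. The catalyst would then decay to palladium black and the olefin would be left as a mixture of internal isomers.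
- Acid-catalysed self-etherification of 3 would consume the alcohol and release water into the catalytic system.
- Chain-length homologues in technical grades of 1 would be carried through unchanged, so a GC-checked single-cut grade is required.

Fallback (no carbon monoxide, and C–C bond formation moved to C2=C3): the fallback sets out from 1. Cross metathesis with commercial benzyl acrylate (C=CC(=O)OCc1ccccc1, 2–3 equiv) is run with the Hoveyda–Grubbs II catalyst and a little 1,4-benzoquinone against olefin migration, in CH2Cl2 at 40 °C. The C21 alkylidene of 1 joins the two-carbon CH–C(=O) end of the acrylate, which should give benzyl (E)-tricos-2-enoate F1 with the correct 23-carbon acyl chain and no possibility of branching. The conjugated C2=C3 bond is then saturated with H2 (1–4 bar) and RhCl(PPh3)3 in toluene/EtOH at room temperature to 40 °C. This homogeneous catalyst does not hydrogenolyse benzyl esters, and the sequence comes back to the route at 6.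

## Further compounds

F1 | step 1 | benzyl (E)-tricos-2-enoate | CCCCCCCCCCCCCCCCCCCC/C=C/C(=O)OCc1ccccc1
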